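I read each flask at 20 s, so I want to know how far the exchange chain has got by then.

| flask | starting complex | incoming ligand | time | remark |
|---|---|---|---|---|
| alpha | 1.5 × 10⁻⁴ M (fed, over 3.0 s) | 0.525 mM | 20 s | the fed solution adds 0.10 times the starting volume |
| zeta | 2.0 × 10⁻⁴ M (fed, over 3.0 s) | 0.525 mM | 20 s | the fed solution adds 0.10 times the starting volume |
| eta | 3.0 × 10⁻⁴ M (fed, over 3.0 s) | 0.525 mM | 20 s | the fed solution adds 0.10 times the starting volume |
| beta | 5.0 × 10⁻⁴ M (fed, over 3.0 s) | 0.525 mM | 20 s | the fed solution adds 0.10 times the starting volume |
| delta | 8.0 × 10⁻⁴ M (fed, over 3.0 s) | 0.525 mM | 20 s | the fed solution adds 0.10 times the starting volume |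

    leaving ligand + starting complex → side product (k1 = 1100 /M/s)
    2 starting complex → homo dimer (k2 = 0.93 /M/s)
    complex with two exchanged + incoming ligand ⇌ leaving ligand + complex with three exchanged (K3 = 1.2, k3 = 920 /M/s)
    starting complex + incoming ligand ⇌ leaving ligand + complex with one exchanged (K4 = 1.4, k4 = 430 /M/s)
    complex with one exchanged + incoming ligand ⇌ leaving ligand + complex with two exchanged (K5 = 1.1, k5 = 53 /M/s)

- a species is counted by the starting complex in it: one homo dimer counts as two
- a doubled species enters its step squared and goes two at a time
- charges are per starting volume, the dose included; the dosed solution carries all of it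
- "hardly changes" means that all values lie within two and a half points (for a concentration: within two and a half percent of the largest)
- run time (alpha): 20 s

1. [complex with three exchanged] at the end for alpha, zeta, eta, beta, delta, in this order
2. how the row runs (rises all the way / rises, then falls / falls, then rises / hardly changes / falls all the way)

My reckoning rests on two times: the reading time and the forward half-life of the second exchange. In alpha, incoming ligand stands above the starting complex, so I treat each exchange as pseudo-first-order in its complex. By the forward step alone, with the other concentrations as charged, in alpha the first exchange has a half-life of 3.1 s and the third 1.4 s. For the second exchange, 53 /M/s times 0.525 mM gives 0.0278 /s, so its forward half-life τ, the bottleneck half-life of complex with one exchanged at charged incoming ligand, is 24.9 s. That is longer than the other two, so I take the second exchange as the rate-limiting step of the chain in alpha.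

The reading time holds 0.803 of τ. Complex with one exchanged present from the first moment would pass the second exchange to a share of 42.7 %. For alpha, thinned by the feed, that gives 5.82 × 10⁻⁵ M of two- and three-exchanged complex together, a deliberately high figure: it allows no delay and no side product. In delta, the charge of starting complex exceeds the incoming ligand, and τ lengthens as that ligand is used. So I expect the row to rise and then fall, though I can't place the turn by hand.

The forecast gives 2.000 × 10⁻⁵ M, 2.200 × 10⁻⁵ M, 2.300 × 10⁻⁵ M, 1.900 × 10⁻⁵ M and 1.200 × 10⁻⁵ M, and says rises, then falls. Its grounds: “At high charge the incoming ligand runs short, leaving ligand builds up and the side product takes starting complex, so the yield peaks near the middle and then drops.” My alpha figure is a different quantity, so it doesn't reproduce the forecast's point.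

The flasks give 1.70 × 10⁻⁵ M, 1.95 × 10⁻⁵ M, 2.26 × 10⁻⁵ M, 2.44 × 10⁻⁵ M and 2.05 × 10⁻⁵ M: rises, then falls, with the turn read at a starting complex concentration of 4.8 × 10⁻⁴ M. In alpha at 20.0 s, complex with one exchanged holds 47.9 % of the charge, against 12.5 % in complex with three exchanged. With 73 % of the incoming ligand left in alpha at 20.0 s, thinned by the feed, τ reckoned at that end concentration stands at 37.7 s. In delta at 20.0 s, 22 % of it is left, so τ reckoned at that end concentration stands at 125 s, and the reading time in delta is 0.160 of that end value.

The numbers of this flask were chosen freely; the flask was simulated.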